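**Retrosynthetic overview**
- The oxolane ring, the C3–C4 bond and the CH2–aryl bond are made last, in one nickel/titanium-catalysed epoxide opening / 5-exo radical cyclisation / aryl cross-coupling between an enantiopure epoxy allyl ether and 4-bromo-1,2-dimethoxybenzene.
- The epoxy allyl ether comes from O-allylation of an erythro aryl epoxy alcohol, made by chelation-controlled reduction of an aryl oxiranyl ketone (3,4,5-trimethoxyphenyllithium + glycidic Weinreb amide).
- The aryl chloride comes from 4-chlorophenol, the Weinreb amide from methyl (R)-glycidate (source of absolute configuration), the aryl bromide from catechol.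
- Ring order: the oxirane is carried in from the chiral pool and consumed; the oxolane is the only ring formed, in the last step.

Assumption: methyl (2R)-oxirane-2-carboxylate is bought as the single enantiomer.

**Route**

Step 1
Reactants: 1 4-chlorophenol
Product: 2 2,6-dibromo-4-chlorophenol
Conditions: Br2 (2.1 equiv), AcOH, 20 °C
Reagents that add atoms: bromine (BrBr)
Why: Electrophilic aromatic bromination; the hydroxyl group directs both bromines ortho because the para position is blocked by chlorine.

Step 2
Reactants: 2 2,6-dibromo-4-chlorophenol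
Product: 3 4-chloro-2,6-dimethoxyphenol
Conditions: NaOMe (6 equiv), CuBr (10 mol%), DMF/MeOH, 110 °C
Reagents that add atoms: sodium methoxide ([Na+].[O-]C)
Why: Copper-catalysed Ullmann-type methoxylation replaces both aryl bromides, while the much less reactive aryl chloride is kept.

Step 3
Reactants: 3 4-chloro-2,6-dimethoxyphenol
Product: 4 5-chloro-1,2,3-trimethoxybenzene
Conditions: MeI, K2CO3, acetone, 56 °C
Reagents that add atoms: iodomethane (CI)
Why: Williamson O-methylation of the phenoxide.

Step 4
Reactants: 5 methyl (2R)-oxirane-2-carboxylate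
Product: 6 potassium (2R)-oxirane-2-carboxylate
Conditions: KOH (1.0 equiv), EtOH, 0 °C
Reagents that add atoms: potassium hydroxide ([K+].[OH-])
Why: Ester saponification at low temperature; the potassium salt precipitates from ethanol and the oxirane stereocentre is not touched.

Step 5
Reactants: 6 potassium (2R)-oxirane-2-carboxylate
Product: 8 (2R)-N-methoxy-N-methyloxirane-2-carboxamide, via mixed pivalic anhydride 7 (not isolated)
Conditions: t-BuCOCl, THF, 0 °C; then MeNH(OMe)·HCl, Et3N, 0 to 20 °C
Reagents that add atoms: pivaloyl chloride (CC(C)(C)C(Cl)=O); N,O-dimethylhydroxylamine hydrochloride (CNOC.Cl)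
Why: Mixed-anhydride amidation (Weinreb amide formation); the amine attacks the less hindered glycidoyl carbonyl of 7, the pivaloyl group is carried only in 7 and leaves as pivalate, and the stereocentre is untouched.

Step 6
Reactants: 4 5-chloro-1,2,3-trimethoxybenzene; 8 (2R)-N-methoxy-N-methyloxirane-2-carboxamide
Product: 10 [(2R)-oxiran-2-yl](3,4,5-trimethoxyphenyl)methanone, via aryllithium 9 (not isolated)
Conditions: Li powder (2.5 equiv), 4,4'-di-tert-butylbiphenyl (5 mol%), THF, −78 °C; solution filtered by cannula onto 8, THF, −78 °C; aq. NH4Cl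
Reagents that add atoms: lithium ([Li])
Why: Arene-catalysed reductive lithiation of the aryl chloride followed by Weinreb ketone synthesis; the chelated tetrahedral adduct prevents over-addition, the oxirane is inert to the aryllithium at −78 °C, and lithium is carried only in 9 and is lost on work-up.

Step 7
Reactants: 10 [(2R)-oxiran-2-yl](3,4,5-trimethoxyphenyl)methanone
Product: 11 (S)-[(2R)-oxiran-2-yl](3,4,5-trimethoxyphenyl)methanol
Conditions: Zn(BH4)2, Et2O, −20 °C
Reagents that add atoms: none
Why: Chelation-controlled ketone reduction; zinc bridges the carbonyl and oxirane oxygens and hydride enters from the face of the oxirane C–H, giving the erythro (anti) alcohol and so the (S)-carbinol that becomes C2 of the target (minor epimer removed by chromatography).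

Step 8
Reactants: 11 (S)-[(2R)-oxiran-2-yl](3,4,5-trimethoxyphenyl)methanol; 12 allyl bromide
Product: 13 (2R)-2-[(S)-(prop-2-en-1-yloxy)(3,4,5-trimethoxyphenyl)methyl]oxirane
Conditions: NaH (added last), Bu4NI (cat.), THF, 0 °C
Reagents that add atoms: none
Why: Williamson etherification; the alkoxide is formed in the presence of excess allyl bromide so that O-allylation outruns Payne rearrangement, and no stereocentre is affected.

Step 9
Reactants: 14 catechol
Product: 15 1,2-dimethoxybenzene
Conditions: MeI, K2CO3, acetone, 56 °C
Reagents that add atoms: iodomethane (CI)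
Why: Double Williamson O-methylation.

Step 10
Reactants: 15 1,2-dimethoxybenzene
Product: 16 4-bromo-1,2-dimethoxybenzene
Conditions: NBS, MeCN, 20 °C
Reagents that add atoms: N-bromosuccinimide (O=C1CCC(=O)N1Br)
Why: Electrophilic aromatic bromination, selective for the position para to a methoxy group.

Step 11
Reactants: 13 (2R)-2-[(S)-(prop-2-en-1-yloxy)(3,4,5-trimethoxyphenyl)methyl]oxirane; 16 4-bromo-1,2-dimethoxybenzene
Product: 17 [(2R,3S,4S)-4-[(3,4-dimethoxyphenyl)methyl]-2-(3,4,5-trimethoxyphenyl)oxolan-3-yl]methanol
Conditions: NiCl2(dme) (10 mol%), 4,4'-di-tert-butyl-2,2'-bipyridine (10 mol%), Cp2TiCl2 (20 mol%), Mn powder (3 equiv), Et3N·HCl (2 equiv), 16 (1.5 equiv), THF/DMPU, 25 °C, slow addition of 13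
Reagents that add atoms: none
Why: Proposed new method: Mn reduces Cp2TiCl2 to Cp2TiCl (trivalent titanium), which opens the oxirane of 13 homolytically at the more substituted C–O bond; the secondary β-titanoxy radical at C3 cyclises 5-exo-trig onto the allyl ether through a chair-like Beckwith–Houk transition state with the aryl group pseudo-equatorial (C2/C3 trans) and the CH2O[Ti] arm cis to the new CH2 radical (C3/C4 cis); this primary radical is captured by ArNi(bipyridine)Br (divalent nickel, from oxidative addition of 16 to zerovalent nickel) to give a trivalent aryl(alkyl)nickel species that reductively eliminates the CH2–aryl bond, while Et3N·HCl cleaves the Ti–O bond to release the free alcohol and Mn turns over both metals; the closest known reaction types are the nickel/titanium co-catalysed branched-selective arylation of epoxides with aryl bromides, the titanocene-mediated epoxy-olefin radical cyclisation (Nugent–RajanBabu) and the nickel-catalysed reductive cyclisation/arylation of haloalkyl allyl ethers, which to my knowledge have not been merged into one catalytic operation.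

**Compound list**

1 | 4-chlorophenol | Oc1ccc(Cl)cc1 | starting material
2 | 2,6-dibromo-4-chlorophenol | Oc1c(Br)cc(Cl)cc1Br | intermediate
3 | 4-chloro-2,6-dimethoxyphenol | COc1cc(Cl)cc(OC)c1O | intermediate
4 | 5-chloro-1,2,3-trimethoxybenzene | COc1cc(Cl)cc(OC)c1OC | intermediate
5 | methyl (2R)-oxirane-2-carboxylate | COC(=O)[C@H]1CO1 | starting material
6 | potassium (2R)-oxirane-2-carboxylate | [K+].[O-]C(=O)[C@H]1CO1 | intermediate
7 | (2R)-oxirane-2-carboxylic 2,2-dimethylpropanoic anhydride | CC(C)(C)C(=O)OC(=O)[C@H]1CO1 | intermediate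
8 | (2R)-N-methoxy-N-methyloxirane-2-carboxamide | CON(C)C(=O)[C@H]1CO1 | intermediate
9 | (3,4,5-trimethoxyphenyl)lithium | [Li]c1cc(OC)c(OC)c(OC)c1 | intermediate
10 | [(2R)-oxiran-2-yl](3,4,5-trimethoxyphenyl)methanone | COc1cc(cc(OC)c1OC)C(=O)[C@H]1CO1 | intermediate
11 | (S)-[(2R)-oxiran-2-yl](3,4,5-trimethoxyphenyl)methanol | O[C@@H](c1cc(OC)c(OC)c(OC)c1)[C@H]1CO1 | intermediate
12 | allyl bromide | C=CCBr | starting material
13 | (2R)-2-[(S)-(prop-2-en-1-yloxy)(3,4,5-trimethoxyphenyl)methyl]oxirane | C=CCO[C@@H](c1cc(OC)c(OC)c(OC)c1)[C@H]1CO1 | intermediate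
14 | catechol | Oc1ccccc1O | starting material
15 | 1,2-dimethoxybenzene | COc1ccccc1OC | intermediate
16 | 4-bromo-1,2-dimethoxybenzene | COc1ccc(Br)cc1OC | intermediate
17 | [(2R,3S,4S)-4-[(3,4-dimethoxyphenyl)methyl]-2-(3,4,5-trimethoxyphenyl)oxolan-3-yl]methanol | COc1ccc(C[C@@H]2CO[C@@H](c3cc(OC)c(OC)c(OC)c3)[C@@H]2CO)cc1OC | target

**Step count**

Total step count: 11. Longest linear sequence: 7 steps (steps 1, 2, 3, 6, 7, 8, 11).

**Steps most likely to fail**

Step 11 (the proposed cascade). The risks are direct arylation of the uncyclised C3 radical, reduction of the cyclised radical to a methyl group, and only moderate diastereoselectivity (about 4–6:1 expected from the related titanocene cyclisations; isomers separable by chromatography). The fallback sets out from 13 and comes back at 17, using known chemistry only. Stoichiometric Cp2TiCl (from Cp2TiCl2 and Zn, THF, 20 °C) effects the known reductive epoxy-olefin radical cyclisation, and the resulting primary alkyltitanium is quenched with I2 to give [(2R,3S,4S)-4-(iodomethyl)-2-(3,4,5-trimethoxyphenyl)oxolan-3-yl]methanol F1. This iodide is then joined to 16 by the established nickel-catalysed cross-electrophile coupling of a primary alkyl iodide with an aryl bromide (NiI2, 4,4'-dimethoxy-2,2'-bipyridine, Zn, NaI, pyridine, DMPU, 60 °C), which tolerates the free alcohol, to give 17.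

Step 6 (aryllithium from an electron-rich aryl chloride and its acylation). The risks are incomplete lithiation, reductive loss of a methoxy group, and attack on the oxirane. The fallback sets out from 4 and comes back at 13, avoiding any aryl-metal reagent and bypassing 10 and 11. A Heck reaction of 4 with methyl acrylate (Pd2(dba)3, P(t-Bu)3, Cy2NMe, dioxane, 100 °C) gives methyl (E)-3-(3,4,5-trimethoxyphenyl)prop-2-enoate F2. Reduction with i-Bu2AlH (CH2Cl2, −78 °C) gives (E)-3-(3,4,5-trimethoxyphenyl)prop-2-en-1-ol F3. Sharpless asymmetric epoxidation (Ti(OiPr)4, D-(−)-diisopropyl tartrate, t-BuOOH, 4 Å sieves, CH2Cl2, −20 °C) gives [(2R,3R)-3-(3,4,5-trimethoxyphenyl)oxiran-2-yl]methanol F4. Ti(OiPr)4-mediated opening with allyl alcohol at the benzylic carbon, with inversion, gives (2R,3S)-3-(prop-2-en-1-yloxy)-3-(3,4,5-trimethoxyphenyl)propane-1,2-diol F5. One-pot terminal epoxide formation (NaH, 1-tosylimidazole, THF, 0 to 20 °C) then delivers 13 as the same diastereomer as in the main route.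

Step 7 (diastereoselective reduction that fixes the C2 configuration). The risk is insufficient erythro selectivity; the wrong carbinol epimer would lead to the enantiomeric series. The fallback sets out from 4 (through 9) and comes back at 11, replacing substrate control by a catalytic kinetic resolution. Aryllithium 9 is added to acrolein (THF, −78 °C) to give racemic 1-(3,4,5-trimethoxyphenyl)prop-2-en-1-ol F6. Sharpless kinetic-resolution epoxidation (Ti(OiPr)4, L-(+)-diisopropyl tartrate, t-BuOOH 0.45 equiv, 4 Å sieves, CH2Cl2, −20 °C) converts the fast-reacting (R)-enantiomer into the erythro epoxy alcohol 11, which is separated from unreacted (S)-F6. The tartrate sense is assigned by analogy with alkyl vinyl carbinols and should be confirmed on the first run.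

**Further compounds**

F1 | step 11 | [(2R,3S,4S)-4-(iodomethyl)-2-(3,4,5-trimethoxyphenyl)oxolan-3-yl]methanol | IC[C@@H]1CO[C@@H](c2cc(OC)c(OC)c(OC)c2)[C@@H]1CO
F2 | step 6 | methyl (E)-3-(3,4,5-trimethoxyphenyl)prop-2-enoate | COC(=O)/C=C/c1cc(OC)c(OC)c(OC)c1
F3 | step 6 | (E)-3-(3,4,5-trimethoxyphenyl)prop-2-en-1-ol | OC/C=C/c1cc(OC)c(OC)c(OC)c1
F4 | step 6 | [(2R,3R)-3-(3,4,5-trimethoxyphenyl)oxiran-2-yl]methanol | OC[C@H]1O[C@@H]1c2cc(OC)c(OC)c(OC)c2
F5 | step 6 | (2R,3S)-3-(prop-2-en-1-yloxy)-3-(3,4,5-trimethoxyphenyl)propane-1,2-diol | C=CCO[C@@H](c1cc(OC)c(OC)c(OC)c1)[C@H](O)CO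
F6 | step 7 | racemic 1-(3,4,5-trimethoxyphenyl)prop-2-en-1-ol | OC(C=C)c1cc(OC)c(OC)c(OC)c1
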